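In a one-step world, with solid substrate passing straight to target at first order, the fraction converted by a given time is the same for any charge. These runs test that picture.

all flasks: reagent 32.2 mM (in portions, 2)

|  | solid substrate | remark | time |
|---|---|---|---|
| grey | 46 mM | the very flask that is asked about, followed so far; portions every 50 min |  |
| blue | 92 mM | run made earlier; portions every 50 min |  |
| flask | 46 mM | the portions of reagent follow each other after 50 min, the first at the start | 2.0 h |

| run | time / min | target / % | solid substrate / % |
|---|---|---|---|
| grey | 3.00 | 0.2 | 99.2 |
| grey | 6.00 | 0.4 | 97.3 |
| grey | 8.00 | 0 | 96.2 |
| grey | 12.0 | 0.6 | 94.8 |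
| grey | 15.0 | 0.9 | 93.8 |
| blue | 25.0 | 0.7 | 95.8 |
| blue | 50.0 | 2.3 | 92.0 |
| blue | 80.0 | 5.0 | 87.9 |
| blue | 90.0 | 5.8 | 85.8 |
| blue | 120 | 7.5 | 81.0 |

(readings scatter by 0.3 percentage points)

- given per volume of solution although it is solid: solid substrate
- at the start none of the solid substrate is in solution
- what has only dissolved of solid substrate counts as not reacted
- the reaction counts as stopped when no species that holds the solid substrate changes by six tenths of a point or more over the second half of the time

* which holds at 2.0 h: what has brought the reaction to rest, or that it has not come to rest (for what has run out or reacted, a solid counts together with what of it has only dissolved) (it is still moving / all of the solid substrate has reacted / the reagent has run out first)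
* amount of target at 2.0 h, in percent of the solid substrate charged

Does the picture hold? No. Grey, the flask asked about, has lost 6.20 % of its solid by 15.0 min, while blue, with twice the charge, has lost less, 4.20 %, even by 25.0 min.

Where did grey's lost solid go? Target stands at 0.9 % at that reading, less than the solid lost. I take the rest to be dissolved and waiting.

When does control change hands? Blue's target rises at 0.0168 h⁻¹, as a fraction of its charge, up to 25.0 min, then at a faster 0.0429 h⁻¹. I put the crossing near that reading: first the solution fills, then reaction in solution keeps a steady pace.

The weak spot: why should that pace pass from blue to this flask? It is my assumption. Both have the same reagent schedule, and if the solution is kept filled, the pace is zero order in the solid. Equal amounts then mean fractions scaled by the charges. Hence the shared slope, blue's later gain of target rescaled to this flask's charge: 0.0859 h⁻¹.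

And at 2.0 h? Blue's last reading, rescaled the same way, gives my estimate for this flask, 15.0 %, less than the reagent charge of 70.0 % of the solid charged. By the shared slope the second hour adds about 8.59 %, more than one point and so past the margin for a stop, and I say it is still moving.

The forecast says it is still moving with 15 %, reasoning that “the rate hardly depends on the solid charged”.

The flask gives it is still moving and 17.5 %.

    solid substrate ⇌ dissolved substrate, rate k1*(cs1 - [dissolved substrate]) while solid is left; crystals form when [dissolved substrate] > cs1 (solubility = 5.80 mM, k = 7.00 × 10⁻⁴ s⁻¹)
    dissolved substrate + reagent → target (k = 0.0180 M⁻¹ s⁻¹)
    2 solid substrate → homo dimer (k = 1.80 × 10⁻⁵ M⁻¹ s⁻¹)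
    solid substrate + target → side product (k = 0.00140 M⁻¹ s⁻¹)

At 2.00 h target is made 4.16 times as fast as it is used up, each step taken net. Over the second hour target in the flask rose at 0.105 h⁻¹, faster than the shared slope of 0.0859 h⁻¹.

For the neighbour read at 3.0 h, the slope added to this flask's result gives 26.1 %. The computed target there is 25.2 %.

(The data were computed on assumed constants; noise was put on by code.)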